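## Structural features

Hansforester J is an open-chain triester of four units joined head to tail: (R)-1-(3,5-dihydroxyphenyl)propan-2-ol (unit A, ring A), an (R)-3-hydroxybutanoate (unit B), a 2,4-dihydroxy-6-[(R)-2-hydroxypropyl]benzoate (unit C, ring C) and a terminal (R)-3-hydroxybutanoate (unit D) with a free hydroxyl. The carbinol oxygen of A carries the carboxyl of B, the carbinol oxygen of B carries the carboxyl on C1 of ring C, and the side-chain carbinol of C carries the carboxyl of D. The four stereocentres are all R secondary methyl carbinols; none is adjacent to another, each being separated from the next by an ester group and at least one methylene, so every centre can come from the chiral pool. The fragile elements are the two beta-acyloxy esters (B and D), which can lose carboxylate by E1cB under base, the ester links, which can transesterify, and the two electron-rich resorcinol rings. Ring C holds a specific trap: when its side-chain carbinol is free, the oxygen can attack the benzoate carbonyl and close a six-membered dihydroisocoumarin lactone, expelling unit B. The real difficulty is the ring C ester, a benzoate flanked by the C2 oxygen and the C6 side chain and bound to a secondary alcohol that is itself beta to an ester, which is a poor case for direct esterification. The key step exploits the fact that C1 (carboxyl), C2 and C4 (hydroxyls) and C6 (alkyl) of ring C show the folding pattern of a linear tetraketide, so the ester can be made on an open-chain acylketene and the ring closed afterwards between C1 and C6.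

## Logic of the disconnections

23 to 22 to 21: the four aryl O–CH2Ph bonds and the Si–O bond of unit D are the last bonds removed. Benzyl ethers fall under neutral hydrogenolysis, which touches no ester and no homobenzylic C–O bond. The silyl ether is taken off one step earlier with buffered fluoride, so that the final operation ends with a filtration. The demand is that neither step is basic.

21 to 20 + 3: the ester C–O bond between the side-chain oxygen of ring C and the carbonyl of unit D is cut. This is an ordinary acylation of an unhindered secondary alcohol, and it brings in unit D as the same 3 that serves elsewhere, which saves the separate synthesis of a benzyl-protected acid. The demand is that acylation of 20 outruns its lactonization, so 20 must meet an already activated acid and no free base.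

20 to 19 to 18: functional-group changes only. The two phenols created with ring C are capped as benzyl ethers, the same class as on ring A, and the silyl ether is then cleaved. The demand is a benzylation mild enough for the beta-acyloxy ester of unit B.

18 to 9 + 15 (key disconnection): the ester C(acyl)–O bond to the unit B oxygen and the aryl C1–C6 bond of ring C are cut together. Ring C and its hindered ester vanish in one operation, leaving the non-aromatic 9 and the simple secondary alcohol 15, of similar size. The demands are aldol regiochemistry in the ring closure, a side-chain protecting group that neither leaves nor lactonizes, and an alcohol that survives 110 °C.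

9 to 6 + 3 (through 7 and 8): the C3–C4 bond of the heptyl chain is cut, the retron of a crossed Claisen condensation that forms the 1,3-diketone. Compound 3 brings the stereocentre already protected. The demand is acylation at the terminal carbon of a dianion, with excess dianion because the product is the stronger acid.

6 to 4 (through 5): the C1–C2 bond of the oxopropyl side chain is cut, corresponding to acylation of 5 at its gamma carbon by an acetyl donor.

15 to 13 + 3 (through 14): the ester C–O bond between the unit A oxygen and the unit B carbonyl is cut. Coupling followed by desilylation reuses 3. The demand is a non-basic desilylation, since the product is a beta-hydroxy ester.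

13 to 10 + 11 (through 12): the aryl–CH2 bond is cut. The stereocentre arrives intact in 11, and the forward step only has to open the epoxide at its CH2 terminus.

3 to 2 to 1: silylation and ester hydrolysis of a pool hydroxy ester. Compound 3 is used three times: for unit B, for carbons C7 to C10 of the polyketide chain, and for unit D.

## Other disconnections considered

Alternative 1: The cut runs through ring A itself, at C1–C2 and C3–C4 counted from the phenol carbon, with C1–C6 re-formed in the electrocyclic step.
- Forward step: 3-[(2R)-2-(tert-butyldimethylsilyloxy)propyl]cyclobut-2-en-1-one A1 would be heated with ethoxyacetylene A2. Four-electron ring opening of A1 gives a vinylketene, [2+2] addition of A2 and a second ring opening give a dienylketene, and six-electron electrocyclization with tautomerization gives 3-ethoxy-5-[(2R)-2-(tert-butyldimethylsilyloxy)propyl]phenol A3.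
- In favour: the 1,3,5-pattern of A3 is fixed by the mechanism, no metal is needed, and the carbinol stereocentre is carried through unchanged.
- Against: ring A is the part of the target that is already one step from two catalogue compounds (10 and 11 give 13 in step 5). A1 needs several steps of its own. The two ring oxygens of A3 emerge differentiated as a phenol and an ethyl ether, which the target does not need, and cleaving the ethyl ether needs a strong Lewis acid before any ester is present.
- Comparison on structure: it addresses the easy arene and leaves the hindered ester of ring C untouched, so the chosen key step would still be needed.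
- Comparison on mechanism: a pericyclic cascade with built-in regiocontrol is the equal of the Grignard epoxide opening in reliability, and it is the better in needing no aryl halide. Stereochemical security is equal, since neither creates a stereocentre.
- Comparison on step economy: it is clearly the weaker, several steps to A3 against one step to 13.

Alternative 2: The cut is the aryl C6–CH2 bond of ring C, and the analogous bond of ring A.
- Forward step: 2,4-bis(benzyloxy)benzoic acid A4 and epoxide 11 would react under palladium diacetate A5, a salt of divalent palladium, with a mono-N-protected amino acid ligand. Carboxylate-directed palladation of the only free ortho C–H of A4, opening of the epoxide at its CH2 carbon and lactonization would give (R)-6,8-bis(benzyloxy)-3-methylisochroman-1-one A6.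
- In favour: one step, with A5 needed only in catalytic amount, gives the whole carbon skeleton of unit C with its stereocentre from the pool. The same lactone A6 could give 13 after hydrolysis and protodecarboxylation.
- Against: A6 is exactly the dihydroisocoumarin that the chosen plan is built to avoid. To reach the target the lactone must be opened, the carbinol masked against reclosure, and the 2,6-disubstituted acid esterified with the hindered alcohol 15. That makes the hardest bond of the molecule by the weakest method.
- Comparison on structure and step economy: it is the better for reaching the ring C skeleton, one step from A4 against steps 1 to 4 plus step 8. For ring A it is the weaker, three steps against one.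
- Comparison on stereochemistry: equal.
- Comparison on mechanism: the chosen plan is the stronger for the decisive ester, because it forms that C–O bond at an sp ketene carbon before the ortho substituents exist.

Alternative 3: The cut is at the two O–C bonds of the unit A carbinol and the ring C side-chain carbinol, which reverts both esters to ketones.
- Forward step: the bis-ketone (2R,5R)-6-{3,5-bis[(benzyloxycarbonyl)oxy]phenyl}-5-methyl-4-oxohexan-2-yl 2,4-bis[(benzyloxycarbonyl)oxy]-6-{(2R,5R)-5-[(benzyloxycarbonyl)oxy]-2-methyl-3-oxohexyl}benzoate A7 would be treated with trifluoroperoxyacetic acid A8 in the presence of a phosphate buffer. Two Baeyer-Villiger insertions with migration of the secondary carbons and retention would give A9, the pentakis(benzyl carbonate) of 23, and hydrogenolysis of A9 would unmask 23.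
- In favour: two ester C–O bonds form in one operation with retention. The secondary carbon should migrate in preference to the CH2 whose beta-oxygen lowers its migratory aptitude. Ester formation is replaced by ketone C–C chemistry.
- Against: in A7 the two migrating stereocentres are alpha to ketones. They are no longer pool carbinols, must be set by asymmetric alkylation, and can epimerize. Both ketones are beta-acyloxy ketones open to E1cB. The resorcinol rings must be deactivated as carbonates against oxidation by A8. The ring C benzoate to the unit B oxygen must still be made by some other means.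
- Comparison on structure: it leaves the central difficulty in place.
- Comparison on mechanism: it is the better in bonds formed per operation and the equal in ending with a single hydrogenolysis, but the weaker in stereochemical security, since two of four centres become labile.
- Comparison on step economy: the weaker, because A7 must be assembled with two new asymmetric steps.

Key step: step 8

Assumption: bromide 10 is taken as a catalogue compound; where it is not stocked, one O-benzylation of 5-bromoresorcinol supplies it and nothing else changes. All four stereocentres of the target are R and all derive from 1 and 11.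

## Route

Step 1
Reactants: 1 ethyl (R)-3-hydroxybutanoate
Product: 2 ethyl (R)-3-(triisopropylsilyloxy)butanoate
Conditions: i-Pr3SiOTf, 2,6-lutidine, CH2Cl2, 0 °C to rt
Reagents that add atoms: triisopropylsilyl trifluoromethanesulfonate, CC(C)[Si](OS(=O)(=O)C(F)(F)F)(C(C)C)C(C)C
Why: O-silylation of a secondary alcohol with a silyl triflate and a hindered pyridine base; the stereocentre is not involved and stays R, and the bulky silyl ether is chosen to withstand amide bases, 110 °C and carbonate later.

Step 2
Reactants: 2 ethyl (R)-3-(triisopropylsilyloxy)butanoate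
Product: 3 (R)-3-(triisopropylsilyloxy)butanoic acid
Conditions: LiOH·H2O, THF/MeOH/H2O, rt; then 1 M HCl to pH 3
Reagents that add atoms: lithium hydroxide, [Li+].[OH-]
Why: Ester saponification by acyl-oxygen cleavage; the triisopropylsilyl ether is stable to aqueous hydroxide at room temperature and the carbinol carbon is not enolizable, so the R configuration is kept.

Step 3
Reactants: 4 2,2,6-trimethyl-4H-1,3-dioxin-4-one
Product: 6 2,2-dimethyl-6-(2-oxopropyl)-4H-1,3-dioxin-4-one, via lithium dienolate 5 (not isolated)
Conditions: 4 (2 equiv), LiN(SiMe3)2 (2 equiv), THF, −78 °C; AcCl (1 equiv), −78 °C; aq NH4Cl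
Reagents that add atoms: acetyl chloride, CC(Cl)=O
Why: Claisen-type acylation of a vinylogous ester enolate: kinetic deprotonation of the 6-methyl group gives dienolate 5, which is acylated at its gamma carbon; the second equivalent of dienolate absorbs the proton of the more acidic keto-dioxinone as it forms.

Step 4
Reactants: 6 2,2-dimethyl-6-(2-oxopropyl)-4H-1,3-dioxin-4-one; 3 (R)-3-(triisopropylsilyloxy)butanoic acid
Product: 9 6-[(6R)-2,4-dioxo-6-(triisopropylsilyloxy)heptyl]-2,2-dimethyl-4H-1,3-dioxin-4-one, via dilithium dienediolate 7 (not isolated), via acyl imidazolide 8 (not isolated)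
Conditions: 3, 1,1'-carbonyldiimidazole, THF, rt (gives 8); separately 6 (2.2 equiv), LiN(i-Pr)2 (4.5 equiv), THF, −78 °C (gives 7); add 8, −78 to −40 °C; aq NH4Cl
Reagents that add atoms: none
Why: Crossed Claisen condensation of a ketone dianion: the first equivalent of amide removes the doubly activated C–H between ketone and dioxinone, the second the terminal methyl C–H, and the dianion reacts at its terminal carbon with the imidazolide. The dianion is used in excess because the 1,3-diketone product is deprotonated as it forms, and the stereocentre lies beta to the acyl carbon and cannot epimerize.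

Step 5
Reactants: 10 1-bromo-3,5-bis(benzyloxy)benzene; 11 (R)-propylene oxide
Product: 13 (R)-1-[3,5-bis(benzyloxy)phenyl]propan-2-ol, via arylmagnesium bromide 12 (not isolated)
Conditions: Mg, I2 (cat.), THF, reflux; then CuI (10 mol %), 11, THF, −30 to 0 °C; aq NH4Cl
Reagents that add atoms: none
Why: CuI-catalysed Grignard opening of a terminal epoxide by SN2 attack at the unsubstituted carbon; the C–O bond at the stereocentre is not broken, so the R configuration of 11 is carried into 13, and CuI suppresses halohydrin formation.

Step 6
Reactants: 13 (R)-1-[3,5-bis(benzyloxy)phenyl]propan-2-ol; 3 (R)-3-(triisopropylsilyloxy)butanoic acid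
Product: 14 (R)-1-[3,5-bis(benzyloxy)phenyl]propan-2-yl (R)-3-(triisopropylsilyloxy)butanoate
Conditions: EDC·HCl, DMAP, CH2Cl2, 0 °C to rt
Reagents that add atoms: none
Why: Steglich esterification of an unhindered secondary alcohol through the acylpyridinium ion; both stereocentres are spectators, and the silyl ether prevents self-condensation of the hydroxy acid.

Step 7
Reactants: 14 (R)-1-[3,5-bis(benzyloxy)phenyl]propan-2-yl (R)-3-(triisopropylsilyloxy)butanoate
Product: 15 (R)-1-[3,5-bis(benzyloxy)phenyl]propan-2-yl (R)-3-hydroxybutanoate
Conditions: HF·pyridine, pyridine, THF, 0 °C to rt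
Reagents that add atoms: none
Why: Fluoride-driven Si–O cleavage in a buffered acidic medium; no alkoxide is generated, so the beta-hydroxy ester is not exposed to retro-aldol cleavage, elimination or acyl migration, and the benzyl ethers are inert.

Step 8
Reactants: 9 6-[(6R)-2,4-dioxo-6-(triisopropylsilyloxy)heptyl]-2,2-dimethyl-4H-1,3-dioxin-4-one; 15 (R)-1-[3,5-bis(benzyloxy)phenyl]propan-2-yl (R)-3-hydroxybutanoate
Product: 18 (R)-4-{[(R)-1-[3,5-bis(benzyloxy)phenyl]propan-2-yl]oxy}-4-oxobutan-2-yl 2,4-dihydroxy-6-[(R)-2-(triisopropylsilyloxy)propyl]benzoate, via acylketene 16 (not isolated), via triketo ester 17 (not isolated)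
Conditions: 9 (1.2 equiv), 15, PhMe, 110 °C; concentrate; Cs2CO3, CH2Cl2/i-PrOH, rt; then AcOH
Reagents that add atoms: none
Why: At about 110 °C dioxinone 9 loses acetone by retro-hetero-Diels-Alder reaction to give acylketene 16, and the hydroxyl of 15 adds to the ketene carbon to give triketo ester 17, so the ester C–O bond is made at an unhindered sp carbon before any ortho substituent exists. Cs2CO3 then forms the enolate at C2, between the ester and the C3 ketone, which adds to the C7 ketone in a 6-exo-trig aldol closure that creates the aryl C1–C6 bond; loss of water and enolization of the C3 and C5 carbonyls, completed on acidification and driven by aromatization, give ring C with hydroxyls at C2 and C4. The closest known reaction type is thermolysis of 2,2-dimethyl-1,3-dioxin-4-ones to acylketenes with capture by alcohols, followed by base-mediated cycloaromatization of 3,5,7-triketo esters to resorcylates. No stereocentre is created, and the three R carbinol centres are not enolizable, so they pass through unchanged. The selectivity needed is aldol closure from C2 to C7 in preference to Claisen closure from C6 onto the ester carbon (which would expel 15) and to O-cyclization to a pyranone. It is secured by a mild carbonate base at room temperature, under which the ester carbonyl is the poorest electrophile and the C7 ketone is the best one that can close a six-membered ring with C2. The silyl ether is a poor leaving group and so resists E1cB loss from the beta-silyloxy ketone, and it keeps the side-chain oxygen from lactonizing onto the new ester. The weakly nucleophilic CH2Cl2/i-PrOH medium and short exposure guard the esters against transesterification and unit B against elimination.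

Step 9
Reactants: 18 (R)-4-{[(R)-1-[3,5-bis(benzyloxy)phenyl]propan-2-yl]oxy}-4-oxobutan-2-yl 2,4-dihydroxy-6-[(R)-2-(triisopropylsilyloxy)propyl]benzoate
Product: 19 (R)-4-{[(R)-1-[3,5-bis(benzyloxy)phenyl]propan-2-yl]oxy}-4-oxobutan-2-yl 2,4-bis(benzyloxy)-6-[(R)-2-(triisopropylsilyloxy)propyl]benzoate
Conditions: BnBr (3 equiv), K2CO3, n-Bu4NI (cat.), DMF, rt to 40 °C
Reagents that add atoms: benzyl bromide, BrCc1ccccc1
Why: Williamson etherification of two phenoxides; carbonate is basic enough for phenols but too weak to enolize the esters at a useful rate, and iodide catalysis with gentle warming brings the chelated C2 hydroxyl to full conversion.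

Step 10
Reactants: 19 (R)-4-{[(R)-1-[3,5-bis(benzyloxy)phenyl]propan-2-yl]oxy}-4-oxobutan-2-yl 2,4-bis(benzyloxy)-6-[(R)-2-(triisopropylsilyloxy)propyl]benzoate
Product: 20 (R)-4-{[(R)-1-[3,5-bis(benzyloxy)phenyl]propan-2-yl]oxy}-4-oxobutan-2-yl 2,4-bis(benzyloxy)-6-[(R)-2-hydroxypropyl]benzoate
Conditions: HF·pyridine, pyridine, THF, 0 °C to rt; pH 7 buffer work-up; crude used at once
Reagents that add atoms: none
Why: Buffered acidic fluoride desilylation; the carbinol is freed as the neutral alcohol and never as an alkoxide, so its attack on the di-ortho-substituted benzoate should stay slow, and 20 is not stored.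

Step 11
Reactants: 20 (R)-4-{[(R)-1-[3,5-bis(benzyloxy)phenyl]propan-2-yl]oxy}-4-oxobutan-2-yl 2,4-bis(benzyloxy)-6-[(R)-2-hydroxypropyl]benzoate; 3 (R)-3-(triisopropylsilyloxy)butanoic acid
Product: 21 (R)-4-{[(R)-1-[3,5-bis(benzyloxy)phenyl]propan-2-yl]oxy}-4-oxobutan-2-yl 2,4-bis(benzyloxy)-6-[(R)-2-{[(R)-3-(triisopropylsilyloxy)butanoyl]oxy}propyl]benzoate
Conditions: 3 (2 equiv), EDC·HCl, DMAP, CH2Cl2, 0 °C (acid activated first, 20 added last)
Reagents that add atoms: none
Why: Steglich esterification; intermolecular acyl transfer from a preformed acylpyridinium ion to the unhindered secondary alcohol should be faster than uncatalysed intramolecular attack on the hindered benzoate, and once acylated the side chain can no longer lactonize.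

Step 12
Reactants: 21 (R)-4-{[(R)-1-[3,5-bis(benzyloxy)phenyl]propan-2-yl]oxy}-4-oxobutan-2-yl 2,4-bis(benzyloxy)-6-[(R)-2-{[(R)-3-(triisopropylsilyloxy)butanoyl]oxy}propyl]benzoate
Product: 22 (R)-4-{[(R)-1-[3,5-bis(benzyloxy)phenyl]propan-2-yl]oxy}-4-oxobutan-2-yl 2,4-bis(benzyloxy)-6-[(R)-2-{[(R)-3-hydroxybutanoyl]oxy}propyl]benzoate
Conditions: HF·pyridine, pyridine, THF, 0 °C to rt
Reagents that add atoms: none
Why: The same acidic fluoride desilylation as in step 7, on the same beta-silyloxy ester motif; the freed hydroxyl is beta to its own ester and has no carbonyl within reach for a favourable ring closure.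

Step 13
Reactants: 22 (R)-4-{[(R)-1-[3,5-bis(benzyloxy)phenyl]propan-2-yl]oxy}-4-oxobutan-2-yl 2,4-bis(benzyloxy)-6-[(R)-2-{[(R)-3-hydroxybutanoyl]oxy}propyl]benzoate
Product: 23 Hansforester J, (R)-4-{[(R)-1-(3,5-dihydroxyphenyl)propan-2-yl]oxy}-4-oxobutan-2-yl 2,4-dihydroxy-6-[(R)-2-{[(R)-3-hydroxybutanoyl]oxy}propyl]benzoate
Conditions: H2 (1 atm), Pd/C (10 wt %), EtOAc/EtOH, rt
Reagents that add atoms: none
Why: Hydrogenolysis of four aryl benzyl ethers on Pd/C under neutral conditions; the ester alkyl C–O bonds are homobenzylic or aliphatic and are not cleaved, no base or acid is present to trigger elimination or acyl migration, and no stereocentre is touched.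

## Compound list

1 | ethyl (R)-3-hydroxybutanoate | CCOC(=O)C[C@@H](C)O | starting material
2 | ethyl (R)-3-(triisopropylsilyloxy)butanoate | CCOC(=O)C[C@@H](C)O[Si](C(C)C)(C(C)C)C(C)C | intermediate
3 | (R)-3-(triisopropylsilyloxy)butanoic acid | OC(=O)C[C@@H](C)O[Si](C(C)C)(C(C)C)C(C)C | intermediate
4 | 2,2,6-trimethyl-4H-1,3-dioxin-4-one | CC1=CC(=O)OC(C)(C)O1 | starting material
5 | lithium dienolate of 4 (lithium 2,2-dimethyl-6-methylene-1,3-dioxin-4-olate) | [Li]OC1=CC(=C)OC(C)(C)O1 | intermediate (not isolated)
6 | 2,2-dimethyl-6-(2-oxopropyl)-4H-1,3-dioxin-4-one | CC(=O)CC1=CC(=O)OC(C)(C)O1 | intermediate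
7 | dilithium dienediolate of 6 (terminal-carbon dianion) | [Li]OC(=C)C=C1C=C(O[Li])OC(C)(C)O1 | intermediate (not isolated)
8 | (R)-1-(1H-imidazol-1-yl)-3-(triisopropylsilyloxy)butan-1-one | O=C(C[C@@H](C)O[Si](C(C)C)(C(C)C)C(C)C)n1ccnc1 | intermediate (not isolated)
9 | 6-[(6R)-2,4-dioxo-6-(triisopropylsilyloxy)heptyl]-2,2-dimethyl-4H-1,3-dioxin-4-one | CC1(C)OC(=O)C=C(CC(=O)CC(=O)C[C@@H](C)O[Si](C(C)C)(C(C)C)C(C)C)O1 | intermediate
10 | 1-bromo-3,5-bis(benzyloxy)benzene | Brc1cc(OCc2ccccc2)cc(OCc2ccccc2)c1 | starting material
11 | (R)-propylene oxide | C[C@@H]1CO1 | starting material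
12 | [3,5-bis(benzyloxy)phenyl]magnesium bromide | Br[Mg]c1cc(OCc2ccccc2)cc(OCc2ccccc2)c1 | intermediate (not isolated)
13 | (R)-1-[3,5-bis(benzyloxy)phenyl]propan-2-ol | C[C@H](Cc1cc(OCc2ccccc2)cc(OCc2ccccc2)c1)O | intermediate
14 | (R)-1-[3,5-bis(benzyloxy)phenyl]propan-2-yl (R)-3-(triisopropylsilyloxy)butanoate | C[C@H](Cc1cc(OCc2ccccc2)cc(OCc2ccccc2)c1)OC(=O)C[C@@H](C)O[Si](C(C)C)(C(C)C)C(C)C | intermediate
15 | (R)-1-[3,5-bis(benzyloxy)phenyl]propan-2-yl (R)-3-hydroxybutanoate | C[C@H](Cc1cc(OCc2ccccc2)cc(OCc2ccccc2)c1)OC(=O)C[C@@H](C)O | intermediate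
16 | (9R)-9-(triisopropylsilyloxy)dec-1-ene-1,3,5,7-tetrone (acylketene) | O=C=CC(=O)CC(=O)CC(=O)C[C@@H](C)O[Si](C(C)C)(C(C)C)C(C)C | intermediate (not isolated)
17 | (R)-4-{[(R)-1-[3,5-bis(benzyloxy)phenyl]propan-2-yl]oxy}-4-oxobutan-2-yl (9R)-3,5,7-trioxo-9-(triisopropylsilyloxy)decanoate | C[C@H](Cc1cc(OCc2ccccc2)cc(OCc2ccccc2)c1)OC(=O)C[C@@H](C)OC(=O)CC(=O)CC(=O)CC(=O)C[C@@H](C)O[Si](C(C)C)(C(C)C)C(C)C | intermediate (not isolated)
18 | (R)-4-{[(R)-1-[3,5-bis(benzyloxy)phenyl]propan-2-yl]oxy}-4-oxobutan-2-yl 2,4-dihydroxy-6-[(R)-2-(triisopropylsilyloxy)propyl]benzoate | C[C@H](Cc1cc(OCc2ccccc2)cc(OCc2ccccc2)c1)OC(=O)C[C@@H](C)OC(=O)c1c(O)cc(O)cc1C[C@@H](C)O[Si](C(C)C)(C(C)C)C(C)C | intermediate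
19 | (R)-4-{[(R)-1-[3,5-bis(benzyloxy)phenyl]propan-2-yl]oxy}-4-oxobutan-2-yl 2,4-bis(benzyloxy)-6-[(R)-2-(triisopropylsilyloxy)propyl]benzoate | C[C@H](Cc1cc(OCc2ccccc2)cc(OCc2ccccc2)c1)OC(=O)C[C@@H](C)OC(=O)c1c(OCc2ccccc2)cc(OCc2ccccc2)cc1C[C@@H](C)O[Si](C(C)C)(C(C)C)C(C)C | intermediate
20 | (R)-4-{[(R)-1-[3,5-bis(benzyloxy)phenyl]propan-2-yl]oxy}-4-oxobutan-2-yl 2,4-bis(benzyloxy)-6-[(R)-2-hydroxypropyl]benzoate | C[C@H](Cc1cc(OCc2ccccc2)cc(OCc2ccccc2)c1)OC(=O)C[C@@H](C)OC(=O)c1c(OCc2ccccc2)cc(OCc2ccccc2)cc1C[C@@H](C)O | intermediate
21 | (R)-4-{[(R)-1-[3,5-bis(benzyloxy)phenyl]propan-2-yl]oxy}-4-oxobutan-2-yl 2,4-bis(benzyloxy)-6-[(R)-2-{[(R)-3-(triisopropylsilyloxy)butanoyl]oxy}propyl]benzoate | C[C@H](Cc1cc(OCc2ccccc2)cc(OCc2ccccc2)c1)OC(=O)C[C@@H](C)OC(=O)c1c(OCc2ccccc2)cc(OCc2ccccc2)cc1C[C@@H](C)OC(=O)C[C@@H](C)O[Si](C(C)C)(C(C)C)C(C)C | intermediate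
22 | (R)-4-{[(R)-1-[3,5-bis(benzyloxy)phenyl]propan-2-yl]oxy}-4-oxobutan-2-yl 2,4-bis(benzyloxy)-6-[(R)-2-{[(R)-3-hydroxybutanoyl]oxy}propyl]benzoate | C[C@H](Cc1cc(OCc2ccccc2)cc(OCc2ccccc2)c1)OC(=O)C[C@@H](C)OC(=O)c1c(OCc2ccccc2)cc(OCc2ccccc2)cc1C[C@@H](C)OC(=O)C[C@@H](C)O | intermediate
23 | Hansforester J, (R)-4-{[(R)-1-(3,5-dihydroxyphenyl)propan-2-yl]oxy}-4-oxobutan-2-yl 2,4-dihydroxy-6-[(R)-2-{[(R)-3-hydroxybutanoyl]oxy}propyl]benzoate | C[C@H](Cc1cc(O)cc(O)c1)OC(=O)C[C@@H](C)OC(=O)c1c(O)cc(O)cc1C[C@@H](C)OC(=O)C[C@@H](C)O | target

## Step count and least certain steps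

Total: 13 steps. Longest linear sequence: 10 steps (steps 1, 2, 6, 7, 8, 9, 10, 11, 12, 13, running from 1 through 3, 14, 15 and 18 to 23).

Step 8 (key step).
- Risk in the thermal stage: the acylketene may be captured by its own enol oxygen (pyranone closure) or may dimerize if capture by the secondary alcohol is slow.
- Risk in the base stage: Claisen-type closure onto the ester with expulsion of 15, E1cB loss of the aroyloxy group from unit B, or transesterification may compete with the aldol closure.
- Fallback: set out from 9 and 15 and return at 19, with the arene made first and the ester second. Treatment of 9 with Et3N in CH2Cl2 should let the dioxinone C5 carbon add to the distal ketone and aromatize with the acetonide intact, giving 7-hydroxy-2,2-dimethyl-5-[(2R)-2-(triisopropylsilyloxy)propyl]-4H-1,3-benzodioxin-4-one F1. Benzylation of its phenol would give the 7-benzyl ether F2. Irradiation of F2 near 300 nm in CH2Cl2 in the presence of 15 should expel acetone and give a quinoketene that the alcohol captures, forming the 4-(benzyloxy)-2-hydroxybenzoate triad F3. Benzylation of the remaining chelated phenol would then give 19.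

Step 4.
- Risk: proton transfer from the acidic diketone product to unreacted dianion may stall conversion; O-acylation may compete; enolization of imidazolide 8 may be followed by loss of silyloxide.
- Fallback: set out from 2 and 6 and return at 9, replacing the Claisen condensation by aldol addition and oxidation. Reduction of 2 with i-Bu2AlH at −78 °C would give (R)-3-(triisopropylsilyloxy)butanal F4. Addition of F4 to dianion 7 at −78 °C would give the aldol 6-[(6R)-4-hydroxy-2-oxo-6-(triisopropylsilyloxy)heptyl]-2,2-dimethyl-4H-1,3-dioxin-4-one F5 as a mixture of carbinol epimers, whose alkoxide is not acidic and cannot quench the dianion. Oxidation of F5 with Dess-Martin periodinane would remove the new carbinol centre and give 9.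

Step 10 (with its consequence for step 11).
- Risk: intramolecular transesterification of the freed carbinol onto the benzoate, closing the dihydroisocoumarin and expelling 15, during desilylation, work-up or the DMAP-mediated acylation. Slow cleavage of the bulky silyl ether may also invite harsher conditions that favour this.
- Fallback: set out from 9 and return at 21, freeing and acylating the carbinol while the carboxyl is locked in the fused acetonide, which only alkoxides open. The benzodioxinone F2 of the step 8 fallback would be desilylated with HF·pyridine to 7-(benzyloxy)-5-[(2R)-2-hydroxypropyl]-2,2-dimethyl-4H-1,3-benzodioxin-4-one F6. Steglich esterification of F6 with 3 would give (R)-1-[7-(benzyloxy)-2,2-dimethyl-4-oxo-4H-1,3-benzodioxin-5-yl]propan-2-yl (R)-3-(triisopropylsilyloxy)butanoate F7. Irradiation of F7 with 15 would give the 4-(benzyloxy)-2-hydroxybenzoate tetrad F8, and benzylation of its chelated phenol would give 21.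

Step 9.
- Risk: incomplete etherification of the hydrogen-bonded C2 hydroxyl, and base-induced E1cB at unit B if the reaction is forced with heat or stronger base.
- Fallback: set out from 18 and return at 19 by a base-free redox condensation, Mitsunobu etherification of both phenols with benzyl alcohol, PPh3 and diisopropyl azodicarboxylate in THF. This activates the benzyl alcohol and does not generate a phenoxide in basic medium, and it makes no new compound.

## Further compounds

F1 | step 8 | 7-hydroxy-2,2-dimethyl-5-[(2R)-2-(triisopropylsilyloxy)propyl]-4H-1,3-benzodioxin-4-one | CC1(C)OC(=O)c2c(C[C@@H](C)O[Si](C(C)C)(C(C)C)C(C)C)cc(O)cc2O1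
F2 | step 8 | 7-(benzyloxy)-2,2-dimethyl-5-[(2R)-2-(triisopropylsilyloxy)propyl]-4H-1,3-benzodioxin-4-one | CC1(C)OC(=O)c2c(C[C@@H](C)O[Si](C(C)C)(C(C)C)C(C)C)cc(OCc3ccccc3)cc2O1
F3 | step 8 | (R)-4-{[(R)-1-[3,5-bis(benzyloxy)phenyl]propan-2-yl]oxy}-4-oxobutan-2-yl 4-(benzyloxy)-2-hydroxy-6-[(R)-2-(triisopropylsilyloxy)propyl]benzoate | C[C@H](Cc1cc(OCc2ccccc2)cc(OCc2ccccc2)c1)OC(=O)C[C@@H](C)OC(=O)c1c(O)cc(OCc2ccccc2)cc1C[C@@H](C)O[Si](C(C)C)(C(C)C)C(C)C
F4 | step 4 | (R)-3-(triisopropylsilyloxy)butanal | O=CC[C@@H](C)O[Si](C(C)C)(C(C)C)C(C)C
F5 | step 4 | 6-[(6R)-4-hydroxy-2-oxo-6-(triisopropylsilyloxy)heptyl]-2,2-dimethyl-4H-1,3-dioxin-4-one (both C4 epimers) | CC1(C)OC(=O)C=C(CC(=O)CC(O)C[C@@H](C)O[Si](C(C)C)(C(C)C)C(C)C)O1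
F6 | step 10 | 7-(benzyloxy)-5-[(2R)-2-hydroxypropyl]-2,2-dimethyl-4H-1,3-benzodioxin-4-one | CC1(C)OC(=O)c2c(C[C@@H](C)O)cc(OCc3ccccc3)cc2O1
F7 | step 10 | (R)-1-[7-(benzyloxy)-2,2-dimethyl-4-oxo-4H-1,3-benzodioxin-5-yl]propan-2-yl (R)-3-(triisopropylsilyloxy)butanoate | CC1(C)OC(=O)c2c(C[C@@H](C)OC(=O)C[C@@H](C)O[Si](C(C)C)(C(C)C)C(C)C)cc(OCc3ccccc3)cc2O1
F8 | step 10 | (R)-4-{[(R)-1-[3,5-bis(benzyloxy)phenyl]propan-2-yl]oxy}-4-oxobutan-2-yl 4-(benzyloxy)-2-hydroxy-6-[(R)-2-{[(R)-3-(triisopropylsilyloxy)butanoyl]oxy}propyl]benzoate | C[C@H](Cc1cc(OCc2ccccc2)cc(OCc2ccccc2)c1)OC(=O)C[C@@H](C)OC(=O)c1c(O)cc(OCc2ccccc2)cc1C[C@@H](C)OC(=O)C[C@@H](C)O[Si](C(C)C)(C(C)C)C(C)C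
F0 | step 9 | none | none
A1 | alternative 1 | 3-[(2R)-2-(tert-butyldimethylsilyloxy)propyl]cyclobut-2-en-1-one | C[C@H](CC1=CC(=O)C1)O[Si](C)(C)C(C)(C)C
A2 | alternative 1 | ethoxyacetylene | CCOC#C
A3 | alternative 1 | 3-ethoxy-5-[(2R)-2-(tert-butyldimethylsilyloxy)propyl]phenol | CCOc1cc(O)cc(C[C@@H](C)O[Si](C)(C)C(C)(C)C)c1
A4 | alternative 2 | 2,4-bis(benzyloxy)benzoic acid | OC(=O)c1ccc(OCc2ccccc2)cc1OCc1ccccc1
A5 | alternative 2 | palladium diacetate | CC(=O)[O-].CC(=O)[O-].[Pd+2]
A6 | alternative 2 | (R)-6,8-bis(benzyloxy)-3-methylisochroman-1-one | C[C@@H]1Cc2cc(OCc3ccccc3)cc(OCc3ccccc3)c2C(=O)O1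
A7 | alternative 3 | (2R,5R)-6-{3,5-bis[(benzyloxycarbonyl)oxy]phenyl}-5-methyl-4-oxohexan-2-yl 2,4-bis[(benzyloxycarbonyl)oxy]-6-{(2R,5R)-5-[(benzyloxycarbonyl)oxy]-2-methyl-3-oxohexyl}benzoate | C[C@H](Cc1cc(OC(=O)OCc2ccccc2)cc(OC(=O)OCc2ccccc2)c1)C(=O)C[C@@H](C)OC(=O)c1c(OC(=O)OCc2ccccc2)cc(OC(=O)OCc2ccccc2)cc1C[C@@H](C)C(=O)C[C@@H](C)OC(=O)OCc1ccccc1
A8 | alternative 3 | trifluoroperoxyacetic acid | OOC(=O)C(F)(F)F
A9 | alternative 3 | pentakis(benzyl carbonate) of 23 | C[C@H](Cc1cc(OC(=O)OCc2ccccc2)cc(OC(=O)OCc2ccccc2)c1)OC(=O)C[C@@H](C)OC(=O)c1c(OC(=O)OCc2ccccc2)cc(OC(=O)OCc2ccccc2)cc1C[C@@H](C)OC(=O)C[C@@H](C)OC(=O)OCc1ccccc1
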